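(The readings come from a simulation with constants of no real substance; the scatter is artificial.)

**Late readings.** You wanted a quick number, so we start at the late end. At 20.0 min the winter flask reads product 25.2% and starting material 55.9%, which leaves 18.9% of the charge unseen. We call unseen material divided by starting material the hold ratio, 0.338.

| flask | starting material | partner | capture agent | remark | time |
|---|---|---|---|---|---|
| winter | 0.35 M | 0.80 equiv | 0.105 M | the very flask that is asked about, followed so far |  |
| flask | 0.35 M | 0.800 equiv | 0.105 M |  | 50 min |

- winter (time / min: product / %, starting material / %): 5.00: 9.1, 67.6; 8.00: 16.0, 63.3; 10.0: 18.5, 60.8; 12.0: 21.3, 59.8; 15.0: 23.4, 56.7; 20.0: 25.2, 55.9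

(each reading ± 0.5 percentage points)

- what was read earlier has a scatter of 0.5 percentage points, one standard deviation

- time up to 50 min at which product stands highest
- the amount of product, in percent of the starting material charged, at that time
- earliest time at which at least nineteen twentieths of that best amount are there, in min
- latest time at which they still are, in min

**Early end.** At 5.00 min the unseen share is larger, 23.3%, yet the ratio reads 0.345, the same within a scatter of 0.5 percentage points. Joining the two ends, we read the unseen share as following starting material, like a fast pre-equilibrium. Our rule for the winter flask is that product equals the charge less starting material times one plus the hold ratio.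

**Our reckoning.** The rule gives no time, but it links two amounts. The forecast's top of 26.5% needs starting material at 54.9%, a further fall of 1.00 point. The last interval gave 0.8 points, less than that fall, and it is a difference of two readings, each with a scatter of 0.5 points. So the readings leave that height unconfirmed, and we would commit to a top near the last reading of 25.2%.

**Your hunch.** The forecast has 26.5% at 50 min, with the window from 19.5 min to 50 min: “Nothing yet shows product loss, so I expect a flat plateau to 50 min.”

**The flask.** Product peaks at 25.1% at 21.5 min, earlier than forecast, and stays within the window from 15.6 min to 30.4 min. By 50.0 min it has dropped to 19.4%.

    partner → second intermediate (k = 0.00310 s⁻¹)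
    starting material ⇌ open intermediate (K = 0.340, k = 0.130 s⁻¹)
    second intermediate → decomposed reagent (k = 0.00220 s⁻¹)
    open intermediate + second intermediate ⇌ product (K = 99.0 L mol⁻¹, k = 0.0560 L mol⁻¹ s⁻¹)
    second intermediate + capture agent → trapped intermediate (k = 0.290 L mol⁻¹ s⁻¹)

**Ratio reused.** At 50.0 min the winter flask holds starting material 60.2%, so the hold ratio gives product 19.5%, and the flask has 19.4%. The neighbour charged with 3.20 equiv of partner ends at 34.1% starting material, so the ratio gives 54.4%, and that flask holds 54.3% product.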